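All runs were computed for an exercise; noise was put on by code.

Start from the easy end: left-handed and right-handed product are mirror images with the same energy, so under thermodynamic control their excess is zero, and that is the zero of the scale. The excess starts high under kinetic control and sinks towards zero as the two products interconvert.

| setting | noon | spring | gamma | eta |
|---|---|---|---|---|
| left-handed substrate | 0.10 M | 0.10 M | 0.10 M | 0.10 M |
| right-handed substrate | 0.10 M | 0.10 M | 0.10 M | 0.10 M |
| partner | 0.081 M | 0.13 M | 0.0600 M | 0.100 M |
| protic impurity | 0.050 M | 0.050 M | 0.0500 M | 0.0500 M |
| free catalyst | 5 mM | 5 mM | 5.0 mM | 5.0 mM |
| remark | run made earlier | run made earlier |  |  |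
| time |  |  | 25 h | 25 h |

| run | time / h | left-handed product / % | right-handed product / % |
|---|---|---|---|
| noon | 0.833 | 0 | 0 |
| noon | 2.50 | 2 | 0 |
| noon | 4.00 | 6 | 6 |
| noon | 6.00 | 7 | 0 |
| noon | 10.0 | 12 | 0 |
| noon | 12.0 | 11 | 0 |
| spring | 0.833 | 3 | 0 |
| spring | 2.50 | 1 | 2 |
| spring | 4.00 | 8 | 0 |
| spring | 6.00 | 13 | 0 |
| spring | 10.0 | 16 | 2 |
| spring | 12.0 | 19 | 4 |

(scatter of a reading: 2 percentage points)

- free catalyst is single-handed; left-handed substrate and right-handed substrate are mirror images of each other, charged as a racemate, each of them at the stated concentration
- the numbers in the tables scatter with a standard deviation of 2 percentage points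
- reactions considered so far: free catalyst + left-handed substrate <-> catalyst intermediate A; partner + catalyst intermediate A -> free catalyst + left-handed product; free catalyst <-> dormant form; free catalyst + right-handed substrate <-> catalyst intermediate B; left-handed product <-> right-handed product; partner + catalyst intermediate B -> free catalyst + right-handed product; partner + protic impurity -> quenched reagent
- an excess is the difference of the two amounts in percent of their sum
- an excess is below zero if the other one leads

* the flask that ends with the higher excess of left-handed product over right-handed product in the product, or "neither" when 2 percentage points or less lies between them (gamma / eta / neither)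
* excess of left-handed product over right-handed product in the product at the end, gamma
* excess of left-handed product over right-handed product in the product at the end, eta

Take first what you need not know well. The partner serves both product-forming steps, and I let gamma's 0.0600 M and eta's 0.100 M of it change the amount of product and not the excess, which is a judgement and not a proof. The time is 25 h in both flasks.

What you must know well is how fast the excess decays. Taking the start as full excess and counting the product as old as the flask, which is rough, I use the loss rate of the excess, meaning the logarithm of the excess lost per hour. From 6.00 h on, the two runs sum to 78.0% left-handed and 6.00% right-handed product. That is an excess of 85.7% at a mean time of 9.33 h, so the loss rate reads 0.0165 /h.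

This reading is weak: the right-handed sum is 6.00%, and each reading in it scatters by 2 percentage points. Doubling that right-handed sum in the reckoning gives 43.6% at 25 h, and halving it gives 81.4%. My own figure is 66.2% for both flasks.

The forecast, reckoned differently, said 65% for gamma and 64% for eta, hence neither: “These effects roughly cancel”.

    free catalyst + left-handed substrate ⇌ catalyst intermediate A (K = 230 /M, k = 680 /M/h)
    partner + catalyst intermediate A → free catalyst + left-handed product (k = 7.80 /M/h)
    free catalyst ⇌ dormant form (K = 2.50, k = 0.00630 /h)
    free catalyst + right-handed substrate ⇌ catalyst intermediate B (K = 16.0 /M, k = 67.0 /M/h)
    left-handed product ⇌ right-handed product (k = 0.00800 /h)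
    partner + catalyst intermediate B → free catalyst + right-handed product (k = 2.80 /M/h)
    partner + protic impurity → quenched reagent (k = 0.150 /M/h)

Gamma gives 74.3% and eta 73.1%, so the answer is neither, both higher than my 66.2%. The half-life of left-handed product by its forward turning alone is 87 h, longer than 25 h. Eta's own loss rate, 0.0125 /h, is slower than the 0.0165 /h I read, and carried to 4.0 d it gives 30.1%, where eta read at that time stands at 29.1%.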